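No proposed step leaves the target or the decomposed reagent, so a flat target below full yield cannot be a balance of forward and back.

| flask | substrate | remark | time |
|---|---|---|---|
| green | 0.29 M | run made earlier |  |
| violet | 0.43 M | run made earlier |  |
| flask | 0.58 M |  | 10 d |

| run | time / d | target / % |
|---|---|---|
| green | 0.625 | 21 |
| green | 1.25 | 40 |
| green | 2.50 | 60 |
| green | 4.00 | 69 |
| green | 8.00 | 67 |
| violet | 0.625 | 21 |
| violet | 2.08 | 55 |
| violet | 4.00 | 67 |
| violet | 6.00 | 67 |
| violet | 8.00 | 66 |

(each reading ± 1.5 percentage points)

- at 10 d, what has stopped the reaction, if anything has (it is still moving / all of the substrate has reacted / forward and back rates have come level)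
- target at 10 d, in percent of the substrate charged

- steps that have been proposed: intermediate B -> decomposed reagent; intermediate A -> intermediate C; substrate <-> intermediate B; substrate -> intermediate A; substrate <-> dormant form; intermediate C -> target
- the reaction counts as stopped when no species that holds the substrate changes by six tenths of a point or more over the second half of the time

Green and violet both read 21% at 0.625 d despite different charges, so their percentage curves are carried to [substrate] = 0.58 M. That charge is higher than either run's, so this is an extrapolation.

First, the flat stretch is replaced by its mean. The 5 readings from 4.00 d onward give a ceiling of 67.2%, the selectivity for target, with a standard error of 0.67 percentage points.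

Next comes the gap to that ceiling. Violet, from 0.625 d to 2.08 d, shows it shrinking at 0.915 d⁻¹. That leaves 0.84 points at 5.00 d, above the stopping line in the conditions.

This is the weak link, since the gap is wanted at 5.00 d and the violet window closes earlier, at 2.08 d. Green's later window, 1.25 d to 2.50 d, gives 1.06 d⁻¹, faster than the violet value. This is the closing rate, the first-order constant at which the gap to the ceiling shrinks. It leaves 0.5 points at 5.00 d, narrowly under the line, and 0.0025 points at 10 d. The reckoning therefore stands at 67.2%, with the substrate reacted.

The forecast says all of the substrate has reacted and 66.5%, within 63.5% to 69%, holding that “the ceiling barely depends on concentration”; its centre lies 0.7 points lower than this reckoning.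

The flask gives 66.7%, and all of the substrate has reacted. Of the charged substrate, 0% remains at 10.0 d. The closing rate put the gap at 5.00 d at 0.5 points, while the largest change over the second half of the time is 0.34 points, smaller than that gap.

    intermediate B → decomposed reagent (k = 0.220 h⁻¹)
    intermediate A → intermediate C (k = 0.0530 h⁻¹)
    substrate ⇌ intermediate B (K = 3.00, k = 0.0660 h⁻¹)
    substrate → intermediate A (k = 0.120 h⁻¹)
    substrate ⇌ dormant form (K = 0.730, k = 0.0790 h⁻¹)
    intermediate C → target (k = 4.10 h⁻¹)

A neighbouring flask with the same charge is read at 2.5 d. From the violet gap at 2.08 d, the closing rate leaves 7.8 points, so target should stand at 59.4%; the computed neighbour gives 60.2%.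

The earlier runs and the new flask were generated by integration with made-up constants; scatter was added.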